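## Retrosynthetic overview

- Ferulate C=C: Horner–Wadsworth–Emmons disconnection to vanillin and a chromenylmethyl phosphonoacetate; the phosphonoacetate also masks the primary OH through the earlier steps.
- Pyran ring (the only ring made; both benzene rings are bought): aryl C8a–O1 bond closed by a light-driven E→Z isomerisation / Ni-photoredox etherification of a bromoaryl (E)-alkenyl tertiary alcohol. The tertiary C–O bond of the stereocentre is never broken.
- C4–C4a bond: iodide-selective Heck coupling of 4-bromo-2-hydroxy-5-iodoacetophenone with a vinyl carbinol.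
- Vinyl carbinol: from (S)-2-methylglycidol, which supplies the only stereocentre, by sulfonium-ylide one-carbon homologation, then selective primary O-acylation.

Assumption: (S)-2-methylglycidol, 4'-bromo-2'-hydroxyacetophenone, diethylphosphonoacetic acid and vanillin are taken as purchasable; the target stereocentre reads as (R) from the SMILES.

## Route

Step 1
Reactants: 1 (S)-2-methylglycidol
Product: 2 (2R)-2-methylbut-3-ene-1,2-diol
Conditions: Me3S+ I− (4.5 equiv), n-BuLi (4.5 equiv), THF, −10 °C → rt; then H2O
Reagents that add atoms: trimethylsulfonium iodide, C[S+](C)C.[I-]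
Why: Epoxide-to-allylic-alcohol one-carbon homologation with dimethylsulfonium methylide: the ylide opens the epoxide at the unhindered CH2 and a second base equivalent triggers α',β-elimination of Me2S to the vinyl carbinol; no bond to the quaternary carbon is touched (S→R is only a CIP priority change) and Payne equilibration of the alkoxide is degenerate, returning the same enantiomer.

Step 2
Reactants: 2 (2R)-2-methylbut-3-ene-1,2-diol; 3 diethylphosphonoacetic acid
Product: 4 (2R)-2-hydroxy-2-methylbut-3-en-1-yl 2-(diethoxyphosphoryl)acetate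
Conditions: DCC (1.1 equiv), DMAP (5 mol%), CH2Cl2, 0 °C → rt
Reagents that add atoms: none
Why: Steglich esterification acylates the primary OH and leaves the hindered tertiary allylic OH free; the stereocentre is not involved.

Step 3
Reactants: 5 1-(4-bromo-2-hydroxyphenyl)ethan-1-one
Product: 6 1-(4-bromo-2-hydroxy-5-iodophenyl)ethan-1-one
Conditions: NIS (1.05 equiv), TsOH·H2O (10 mol%), MeCN, rt
Reagents that add atoms: N-iodosuccinimide, O=C1CCC(=O)N1I
Why: Electrophilic aromatic iodination goes para to the phenol OH (C5), the less hindered of the two activated positions, since C3 is flanked by OH and Br.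

Step 4
Reactants: 4 (2R)-2-hydroxy-2-methylbut-3-en-1-yl 2-(diethoxyphosphoryl)acetate; 6 1-(4-bromo-2-hydroxy-5-iodophenyl)ethan-1-one
Product: 7 (2R,3E)-4-(5-acetyl-2-bromo-4-hydroxyphenyl)-2-hydroxy-2-methylbut-3-en-1-yl 2-(diethoxyphosphoryl)acetate
Conditions: Pd(OAc)2 (5 mol%), n-Bu4NCl (1 equiv), NaHCO3 (2.5 equiv), DMF, 60 °C
Reagents that add atoms: none
Why: Mizoroki–Heck coupling under ligand-free Jeffery conditions reacts at C–I and spares C–Br; the tertiary carbinol has no carbinol H, so β-hydride elimination can only give the (E)-styrene, and the stereocentre is untouched.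

Step 5
Reactants: 7 (2R,3E)-4-(5-acetyl-2-bromo-4-hydroxyphenyl)-2-hydroxy-2-methylbut-3-en-1-yl 2-(diethoxyphosphoryl)acetate
Product: 9 [(2R)-6-acetyl-7-hydroxy-2-methyl-2H-chromen-2-yl]methyl 2-(diethoxyphosphoryl)acetate, via Z-alkene 8 (not isolated)
Conditions: Ir[dF(CF3)ppy]2(dtbbpy)PF6 (1 mol%), NiBr2·glyme (10 mol%), dtbbpy (10 mol%), quinuclidine (20 mol%), K2CO3 (1.5 equiv), 3 Å MS, degassed MeCN (0.02 M), 450 nm LEDs, 25 °C
Reagents that add atoms: none
Why: Proposed new method: one-flask triplet-sensitised E→Z isomerisation / Ni-photoredox intramolecular C(sp2)–O coupling of a tertiary alcohol — the Ir sensitiser (ET ≈ 61 kcal/mol) pumps the conjugated E-styrene to the twisted, higher-triplet-energy Z-isomer 8, whose tertiary OH sits next to the C–Br carbon; Ni(0) inserts into the C–Br bond (activated para to acetyl), the tertiary alkoxide closes a seven-membered oxanickelacycle (no β-H on the carbinol carbon, and the only other OH is acylated), and photocatalytic oxidation to Ni(III) drives C–O reductive elimination to the 2H-chromene, draining 8 from the photostationary mixture; the O–C2 bond is never broken, so (R) is carried through; closest known reactions are Ir/Ni metallaphotoredox etherification of aryl bromides with primary and secondary alcohols and energy-transfer E→Z isomerisation–cyclisation routes to coumarins.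

Step 6
Reactants: 9 [(2R)-6-acetyl-7-hydroxy-2-methyl-2H-chromen-2-yl]methyl 2-(diethoxyphosphoryl)acetate; 10 vanillin
Product: 11 [(2R)-6-acetyl-7-hydroxy-2-methyl-2H-chromen-2-yl]methyl (2E)-3-(4-hydroxy-3-methoxyphenyl)prop-2-enoate
Conditions: 10 (1.3 equiv), LiCl (3 equiv), DBU (3.5 equiv), MeCN, rt → 40 °C; then pH 6 buffer
Reagents that add atoms: none
Why: Horner–Wadsworth–Emmons olefination under Masamune–Roush conditions gives the (E)-cinnamate; the Li-chelated phosphonate is far more acidic and nucleophilic than the chelated aryl methyl ketone, and the mild amine base leaves the ester and the C2 stereocentre alone.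

## Compound list

1 | (S)-2-methylglycidol [(2S)-(2-methyloxiran-2-yl)methanol] | OC[C@@]1(C)CO1 | starting material
2 | (2R)-2-methylbut-3-ene-1,2-diol | OC[C@@](O)(C)C=C | intermediate
3 | diethylphosphonoacetic acid [2-(diethoxyphosphoryl)acetic acid] | CCOP(=O)(OCC)CC(=O)O | starting material
4 | (2R)-2-hydroxy-2-methylbut-3-en-1-yl 2-(diethoxyphosphoryl)acetate | CCOP(=O)(OCC)CC(=O)OC[C@@](O)(C)C=C | intermediate
5 | 1-(4-bromo-2-hydroxyphenyl)ethan-1-one | CC(=O)c1ccc(Br)cc1O | starting material
6 | 1-(4-bromo-2-hydroxy-5-iodophenyl)ethan-1-one | CC(=O)c1cc(I)c(Br)cc1O | intermediate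
7 | (2R,3E)-4-(5-acetyl-2-bromo-4-hydroxyphenyl)-2-hydroxy-2-methylbut-3-en-1-yl 2-(diethoxyphosphoryl)acetate | CCOP(=O)(OCC)CC(=O)OC[C@@](O)(C)/C=C/c1cc(C(C)=O)c(O)cc1Br | intermediate
8 | (2R,3Z)-4-(5-acetyl-2-bromo-4-hydroxyphenyl)-2-hydroxy-2-methylbut-3-en-1-yl 2-(diethoxyphosphoryl)acetate | CCOP(=O)(OCC)CC(=O)OC[C@@](O)(C)/C=C\c1cc(C(C)=O)c(O)cc1Br | intermediate (not isolated)
9 | [(2R)-6-acetyl-7-hydroxy-2-methyl-2H-chromen-2-yl]methyl 2-(diethoxyphosphoryl)acetate | CCOP(=O)(OCC)CC(=O)OC[C@@]1(C)C=Cc2cc(C(C)=O)c(O)cc2O1 | intermediate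
10 | vanillin (4-hydroxy-3-methoxybenzaldehyde) | COc1cc(C=O)ccc1O | starting material
11 | [(2R)-6-acetyl-7-hydroxy-2-methyl-2H-chromen-2-yl]methyl (2E)-3-(4-hydroxy-3-methoxyphenyl)prop-2-enoate (CNP0375196.1) | COc1cc(/C=C/C(=O)OC[C@@]2(C)C=Cc3cc(C(C)=O)c(O)cc3O2)ccc1O | target

## Step count and risks

Total steps: 6. Longest linear sequence: 5 (steps 1, 2, 4, 5, 6 from compound 1); step 3 is a one-step side branch.

Steps most likely to fail:

**Step 5 (the proposed new step).** The risks are:
- the o-hydroxyacetophenone unit may chelate and sequester Ni;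
- the hindered Ni–aryl may protodebrominate before the tertiary alkoxide binds;
- adventitious water may couple to give a 4-hydroxyarene, which would cyclise with racemisation;
- sensitised C2–O1 ring-opening of the 2H-chromene product (photochromism) would erode ee, so ee must be checked by chiral HPLC and irradiation stopped at full conversion.

Fallback with known chemistry, setting out from 7: run the energy-transfer isomerisation alone (Ir(ppy)3 1 mol%, MeCN, 450 nm) and isolate the Z-alkene 8. Then close the ring thermally by Pd-catalysed intramolecular C–O coupling of the tertiary alcohol with the aryl bromide (Pd(OAc)2, Tol-BINAP or t-BuXPhos, Cs2CO3, toluene, 80 °C). This comes back to the route at 9. No compound outside the list is made (F0).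

**Step 1.** The ylide homologation is run on an unprotected epoxy alcohol, and the small diol is water-soluble and volatile, so isolation may be poor. Fallback, setting out from 1: open the epoxide with (phenylselanyl)methyllithium (from bis(phenylselanyl)methane and n-BuLi, THF, −78 → 0 °C) to give (2R)-2-methyl-4-(phenylselanyl)butane-1,2-diol F1, which is lipophilic and easy to purify. Oxidise with H2O2 (THF, 0 °C) to the selenoxide (2R)-2-methyl-4-(phenylseleninyl)butane-1,2-diol F2. On warming to 40–50 °C with i-Pr2NH this undergoes syn-elimination, which can only go toward C3, and the route is rejoined at 2.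

**Step 6.** DBU deprotonates vanillin, and the resulting phenoxide is a poor electrophile, so the olefination may stall or let the aryl methyl ketone compete. Fallback, setting out from 9 and 10: silylate 10 (TBSCl, imidazole, DMF) to 4-[(tert-butyldimethylsilyl)oxy]-3-methoxybenzaldehyde F3. Olefinate 9 with F3 (LiCl, i-Pr2NEt, MeCN, rt) to [(2R)-6-acetyl-7-hydroxy-2-methyl-2H-chromen-2-yl]methyl (2E)-3-{4-[(tert-butyldimethylsilyl)oxy]-3-methoxyphenyl}prop-2-enoate F4. Remove the silyl group with AcOH-buffered TBAF (THF, 0 °C) to come back at 11.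

## Further compounds

F1 | step 1 | (2R)-2-methyl-4-(phenylselanyl)butane-1,2-diol | OC[C@@](O)(C)CC[Se]c1ccccc1
F2 | step 1 | (2R)-2-methyl-4-(phenylseleninyl)butane-1,2-diol (selenoxide, mixture at Se) | OC[C@@](O)(C)CC[Se](=O)c1ccccc1
F0 | step 5 | none | none
F3 | step 6 | 4-[(tert-butyldimethylsilyl)oxy]-3-methoxybenzaldehyde | COc1cc(C=O)ccc1O[Si](C)(C)C(C)(C)C
F4 | step 6 | [(2R)-6-acetyl-7-hydroxy-2-methyl-2H-chromen-2-yl]methyl (2E)-3-{4-[(tert-butyldimethylsilyl)oxy]-3-methoxyphenyl}prop-2-enoate | COc1cc(/C=C/C(=O)OC[C@@]2(C)C=Cc3cc(C(C)=O)c(O)cc3O2)ccc1O[Si](C)(C)C(C)(C)C
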